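**Plan**
1. Retrosynthesis: both (Z)-butylidene butenolides are opened at O2–C3 / O2'–C3' (silver cycloisomerisation) and C3a–C3 / C3a'–C3' (Sonogashira) to a tricyclic bis(β-keto ester). The C6' carbinol is traced back to a ketone and then to a nitro group.
2. The bicyclo[2.2.2]octane is then cut at C5'–C6' and C4'–C7 in one operation. The enabling feature is that C6' (the carbinol carbon, umpoled as a nitronate) and C7 (β to the ring-A carbonyl C1 through C7a) are 1,4-related through C7'–C6, while the C5'–C4' unit that joins them is β,α to C3a', the enol-lactone carbon of ring B, i.e. a latent vinyl ketone.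
3. The seco compound falls into a C4 nitroalkene acetal (C6', C7', C6, C7), a β-keto ester for ring B (bond C7'–C7a', Michael) and methyl 3-oxopent-4-enoate for ring A (bonds C5–C6, Michael, and C7=C7a, Knoevenagel).
4. Forward: C7'–C7a' bond, then ring A, then unmasking of the vinyl ketone, then the double Michael cascade that closes ring B and the bridging ring, then Nef, bis-triflation, C6'–OH, twofold Sonogashira and twofold lactonisation.
5. Stereochemistry: C7' and C6 come from two catalytic Michael additions. C4' and C7 are relayed from them by the tether in the cascade. C6' comes from face-selective reduction and Mitsunobu inversion. Both alkenes are (Z) by anti-oxymetalation.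

Key step: step 8

Remark: phthalide locants are used throughout (unprimed: the unit whose ring A stays a monocyclic cyclohexene, C1, O2, C3, C3a, C4–C7, C7a, C8; primed: the bridged unit B). β-Keto esters are drawn as keto tautomers, and their epimerisable centres (C7a, C7a', and C6' while it carries NO2) are left unassigned because they are erased later.

Step 1
Reactants: 1 3-(phenylsulfanyl)propanoic acid; 2 potassium methyl malonate
Product: 4 methyl 3-oxo-5-(phenylsulfanyl)pentanoate, via acyl imidazolide 3 (not isolated)
Conditions: CDI, THF, rt; then 2, MgCl2, Et3N, MeCN, rt to 45 °C; 1 M HCl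
Reagents that add atoms: none
Why: Decarboxylative Claisen condensation of a magnesium malonate half-ester with an acyl imidazolide (Masamune–Brooks reaction), a standard route to β-keto esters that leaves the sulfide untouched.

Step 2
Reactants: 5 4,4-diethoxybut-1-ene
Product: 6 (E)-4,4-diethoxy-1-nitrobut-1-ene
Conditions: AgNO2 (3 equiv), TEMPO (0.4 equiv), 4 Å MS, 1,2-dichloroethane, 70 °C
Reagents that add atoms: silver nitrite, [Ag+].[O-]N=O
Why: Radical nitration of a terminal alkene (NO2 radical addition, then loss of the vinylic hydrogen) should give the conjugated (E)-nitroalkene directly under neutral conditions that spare the acetal.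

Step 3
Reactants: 4 methyl 3-oxo-5-(phenylsulfanyl)pentanoate; 6 (E)-4,4-diethoxy-1-nitrobut-1-ene
Product: 7 methyl 2-[(2S)-4,4-diethoxy-1-nitrobutan-2-yl]-3-oxo-5-(phenylsulfanyl)pentanoate (C2 epimers)
Conditions: 1-[3,5-bis(trifluoromethyl)phenyl]-3-[trans-2-(dimethylamino)cyclohexyl]thiourea (10 mol%, enantiomer giving the (7'S)-adduct), toluene, rt
Reagents that add atoms: none
Why: Bifunctional amine–thiourea catalysed Michael addition of a β-keto ester to a nitroalkene forms C7'–C7a'; the catalyst binds the nitro group and delivers the enol to one face, which should set C7' (S), the catalyst enantiomer being chosen accordingly.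

Step 4
Reactants: 7 methyl 2-[(2S)-4,4-diethoxy-1-nitrobutan-2-yl]-3-oxo-5-(phenylsulfanyl)pentanoate
Product: 8 methyl 2-[(2S)-1-nitro-4-oxobutan-2-yl]-3-oxo-5-(phenylsulfanyl)pentanoate (C2 epimers)
Conditions: 1 M HCl, THF, rt
Reagents that add atoms: water, O
Why: Acid-catalysed acetal hydrolysis; C7' is not α to the new carbonyl and cannot epimerise, and nitro group, β-keto ester and sulfide are inert.

Step 5
Reactants: 9 methyl 5-methoxy-3-oxopentanoate
Product: 10 methyl 3-oxopent-4-enoate (Nazarov reagent)
Conditions: p-TsOH·H2O (1 mol%), hydroquinone (trace), 110 °C, reduced pressure, distilled and used at once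
Reagents that add atoms: none
Why: Acid-catalysed β-elimination of methanol from a β-methoxy ketone, the usual preparation of this annulation reagent from its commercial precursor.

Step 6
Reactants: 8 methyl 2-[(2S)-1-nitro-4-oxobutan-2-yl]-3-oxo-5-(phenylsulfanyl)pentanoate; 10 methyl 3-oxopent-4-enoate
Product: 12 methyl (3S)-3-[(2S)-3-(methoxycarbonyl)-1-nitro-4-oxo-6-(phenylsulfanyl)hexan-2-yl]-6-oxocyclohex-1-ene-1-carboxylate, via keto aldehyde Michael adduct 11 (not isolated)
Conditions: (R)-α,α-diphenylprolinol trimethylsilyl ether (20 mol%), PhCO2H (20 mol%), 10 (1.5 equiv), CH2Cl2, 4 Å MS, 0 °C to rt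
Reagents that add atoms: none
Why: Enamine-catalysed Michael addition of an aldehyde to a vinyl ketone followed by intramolecular Knoevenagel condensation (Robinson-type annulation); the catalyst shields one enamine face so that C5 should be attached to C6 under catalyst control (6R in 11, 6S in 12 after the priority change), and the 1,3-dicarbonyl methylene then condenses with the aldehyde to close ring A as the alkylidene β-keto ester.

Step 7
Reactants: 12 methyl (3S)-3-[(2S)-3-(methoxycarbonyl)-1-nitro-4-oxo-6-(phenylsulfanyl)hexan-2-yl]-6-oxocyclohex-1-ene-1-carboxylate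
Product: 14 methyl (3S)-3-[(2S)-3-(methoxycarbonyl)-1-nitro-4-oxohex-5-en-2-yl]-6-oxocyclohex-1-ene-1-carboxylate, via sulfoxide 13 (not isolated)
Conditions: mCPBA (1.05 equiv), CH2Cl2, −78 °C; aq. NaHCO3; then toluene, CaCO3, 80 °C; used crude
Reagents that add atoms: none
Why: Sulfide oxidation followed by thermal syn-elimination of the sulfoxide unmasks the vinyl ketone under neutral conditions; the electron-poor ring-A alkene is inert to the peracid and no base is present that could start the cascade early.

Step 8
Reactants: 14 methyl (3S)-3-[(2S)-3-(methoxycarbonyl)-1-nitro-4-oxohex-5-en-2-yl]-6-oxocyclohex-1-ene-1-carboxylate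
Product: 15 tricyclic nitro diketo diester (dimethyl 10-nitro-2,7-dioxodecahydro-1,4-ethanonaphthalene-3,8-dicarboxylate; ring A with C3a=O and C7a–CO2Me, cis-fused through C6–C7' and C7–C4' to the bicyclo[2.2.2]octanone ring B with C3a'=O, C7a'–CO2Me and C6'–NO2; ring A on the side of the C5'–C6' bridge; C6, C7, C4', C7' as in 23)
Conditions: Cs2CO3 (30 mol%), MeCN (0.01 M), 0 °C to rt; AcOH quench
Reagents that add atoms: none
Why: Carbonate generates the nitronate at C6', which adds in a 6-endo-trig Michael addition to the terminal carbon C5' of the vinyl ketone and closes ring B; the regiodefined ketone enolate at C4' formed in this event then adds in a 6-exo-trig Michael addition to C7 of the ring-A alkylidene β-keto ester, closing the bridging ring of the bicyclo[2.2.2]octanone, and the charge ends on the stabilised ring-A β-keto ester enolate. The closest known reaction types are base-mediated double Michael annulations of vinyl ketone β-keto esters with 2-carbomethoxycyclohexenones and nitro-Michael/Michael cascades. C4' and C7 are set by the tether: the two-atom C6–C7 bridge can only span C7' and C4' on one face of ring B (boat), and C4' can only reach the face of the ring-A alkene that carries C7', so the fusion is cis and, with C6 (S) and C7' (S) in place, ring A lies over the C5'–C6' bridge as in the target. C6', C7a and C7a' form as epimerisable centres that are erased later. The selectivity needed is C-attack by C6' and then by C4' rather than by the more acidic C7a' centre or by oxygen; attack of C7a' or C6' on C7 would give four-membered rings and O-attack is reversible, so only the desired path is productive, and high dilution suppresses intermolecular addition.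

Step 9
Reactants: 15 tricyclic nitro diketo diester
Product: 16 tricyclic triketo diester (dimethyl 2,7,10-trioxodecahydro-1,4-ethanonaphthalene-3,8-dicarboxylate; C6' ketone, otherwise as 15)
Conditions: NaOMe (3.3 equiv), MeOH, 0 °C; then aq. TiCl3 (4 equiv), NH4OAc buffer (pH 5–6), rt
Reagents that add atoms: water, O
Why: Titanium(III)-mediated Nef reaction (nitronate reduced to the imine, which is hydrolysed to the ketone); the buffered conditions spare the two β-keto esters, and C7' is now a bridgehead and cannot epimerise.

Step 10
Reactants: 16 tricyclic triketo diester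
Product: 17 bis(enol triflate) keto diester (C3a–OTf with C7a=C3a in ring A, C3a'–OTf with C7a'=C3a' in ring B, C6' ketone; C6, C7, C4', C7' as in 23)
Conditions: NaH (2.1 equiv), THF, 0 °C; then PhNTf2 (2.3 equiv), 0 °C to rt
Reagents that add atoms: N-phenyl-bis(trifluoromethanesulfonimide), O=S(=O)(N(c1ccccc1)S(=O)(=O)C(F)(F)F)C(F)(F)F
Why: O-Triflation of the two β-keto ester enolates (enol triflate formation); ring B can enolise only towards C7a' because C4' is a bridgehead (Bredt's rule), ring A gives the conjugated C7a=C3a enolate, and the limiting base leaves the far less acidic C6' ketone alone.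

Step 11
Reactants: 17 bis(enol triflate) keto diester
Product: 18 (6'R)-alcohol (hydroxyl on the face of ring A, the 6'-epimer of the target carbinol; otherwise as 17)
Conditions: NaBH4 (1.2 equiv), CeCl3·7H2O (1.2 equiv), MeOH/THF, −78 °C
Reagents that add atoms: none
Why: Luche reduction of the only ketone; hydride should approach C6' from the open face next to the sp2 C7a'=C3a' bridge, because C5 of ring A hangs over the other face, which places the hydroxyl syn to ring A.

Step 12
Reactants: 18 (6'R)-alcohol
Product: 19 (6'S)-4-nitrobenzoate (inverted at C6', ester oxygen next to the C7a'=C3a' bridge as in the target; otherwise as 17)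
Conditions: 4-nitrobenzoic acid (4 equiv), PPh3 (4 equiv), DIAD (4 equiv), toluene, 0 to 40 °C
Reagents that add atoms: 4-nitrobenzoic acid, OC(=O)c1ccc(cc1)[N+](=O)[O-]
Why: Mitsunobu reaction with an acidic carboxylic acid, the variant used for hindered secondary alcohols; SN2 displacement of the oxyphosphonium group from the open face inverts C6' to the target configuration and leaves the oxygen protected as an ester that step 14 removes.

Step 13
Reactants: 19 (6'S)-4-nitrobenzoate; 20 pent-1-yne
Product: 21 bis(pent-1-ynyl) diester 4-nitrobenzoate (pent-1-ynyl at C3a and at C3a', CO2Me at C7a and at C7a')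
Conditions: 20 (4 equiv), Pd(PPh3)2Cl2 (5 mol%), CuI (10 mol%), iPr2NH (4 equiv), THF, rt
Reagents that add atoms: none
Why: Twofold Sonogashira coupling of the electron-poor β-triflyloxy enoates, which react at room temperature, installs C3/C8 and C3'/C8' with their propyl groups.

Step 14
Reactants: 21 bis(pent-1-ynyl) diester 4-nitrobenzoate
Product: 22 hydroxy bis(enynoic acid) (CO2H at C7a and C7a', pent-1-ynyl at C3a and C3a', free 6'S hydroxyl)
Conditions: LiOH·H2O (10 equiv), THF/MeOH/H2O 3:1:1, rt to 40 °C; 1 M HCl to pH 3
Reagents that add atoms: lithium hydroxide, [Li+].[OH-]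
Why: Saponification of the two methyl esters and of the 4-nitrobenzoate in one operation; no stereocentre is α to a carbonyl group, so none can epimerise.

Step 15
Reactants: 22 hydroxy bis(enynoic acid)
Product: 23 target, (3Z,3'Z)-6'-hydroxy phthalide dimer linked C6–C7' and C7–C4', (6S,7R,4'R,6'S,7'S)
Conditions: AgNO3 (20 mol%), acetone, rt, dark
Reagents that add atoms: none
Why: Silver(I)-catalysed 5-exo-dig cycloisomerisation of (Z)-2-en-4-ynoic acids (anti-oxymetalation, protodemetalation) should close both γ-butylidene butenolides with (Z) geometry; the C6' hydroxyl is held away from both alkynes and both carbonyl groups by the rigid bicycle.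

**Compound list**
1 | 3-(phenylsulfanyl)propanoic acid | OC(=O)CCSc1ccccc1 | starting material
2 | potassium methyl malonate | [K+].[O-]C(=O)CC(=O)OC | starting material
3 | 1-(imidazol-1-yl)-3-(phenylsulfanyl)propan-1-one (acyl imidazolide) | O=C(CCSc1ccccc1)n1ccnc1 | intermediate
4 | methyl 3-oxo-5-(phenylsulfanyl)pentanoate | COC(=O)CC(=O)CCSc1ccccc1 | intermediate
5 | 4,4-diethoxybut-1-ene | C=CCC(OCC)OCC | starting material
6 | (E)-4,4-diethoxy-1-nitrobut-1-ene | CCOC(C/C=C/[N+](=O)[O-])OCC | intermediate
7 | methyl 2-[(2S)-4,4-diethoxy-1-nitrobutan-2-yl]-3-oxo-5-(phenylsulfanyl)pentanoate | CCOC(OCC)C[C@H](C[N+](=O)[O-])C(C(=O)OC)C(=O)CCSc1ccccc1 | intermediate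
8 | methyl 2-[(2S)-1-nitro-4-oxobutan-2-yl]-3-oxo-5-(phenylsulfanyl)pentanoate | O=CC[C@H](C[N+](=O)[O-])C(C(=O)OC)C(=O)CCSc1ccccc1 | intermediate
9 | methyl 5-methoxy-3-oxopentanoate | COCCC(=O)CC(=O)OC | starting material
10 | methyl 3-oxopent-4-enoate | C=CC(=O)CC(=O)OC | intermediate
11 | methyl (6R,7S)-6-formyl-8-(methoxycarbonyl)-7-(nitromethyl)-3,9-dioxo-11-(phenylsulfanyl)undecanoate | O=C[C@H](CCC(=O)CC(=O)OC)[C@H](C[N+](=O)[O-])C(C(=O)OC)C(=O)CCSc1ccccc1 | intermediate
12 | methyl (3S)-3-[(2S)-3-(methoxycarbonyl)-1-nitro-4-oxo-6-(phenylsulfanyl)hexan-2-yl]-6-oxocyclohex-1-ene-1-carboxylate | COC(=O)C1=C[C@H](CCC1=O)[C@H](C[N+](=O)[O-])C(C(=O)OC)C(=O)CCSc1ccccc1 | intermediate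
13 | methyl (3S)-3-[(2S)-3-(methoxycarbonyl)-1-nitro-4-oxo-6-(phenylsulfinyl)hexan-2-yl]-6-oxocyclohex-1-ene-1-carboxylate | COC(=O)C1=C[C@H](CCC1=O)[C@H](C[N+](=O)[O-])C(C(=O)OC)C(=O)CCS(=O)c1ccccc1 | intermediate
14 | methyl (3S)-3-[(2S)-3-(methoxycarbonyl)-1-nitro-4-oxohex-5-en-2-yl]-6-oxocyclohex-1-ene-1-carboxylate | COC(=O)C1=C[C@H](CCC1=O)[C@H](C[N+](=O)[O-])C(C(=O)OC)C(=O)C=C | intermediate
15 | tricyclic nitro diketo diester (dimethyl 10-nitro-2,7-dioxodecahydro-1,4-ethanonaphthalene-3,8-dicarboxylate, C6, C7, C4', C7' as in 23) | COC(=O)C2C(=O)CC[C@@H]1[C@H]3C(C(=O)OC)C(=O)[C@H](CC3[N+](=O)[O-])[C@H]21 | intermediate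
16 | tricyclic triketo diester (dimethyl 2,7,10-trioxodecahydro-1,4-ethanonaphthalene-3,8-dicarboxylate) | COC(=O)C2C(=O)CC[C@@H]1[C@H]3C(C(=O)OC)C(=O)[C@H](CC3=O)[C@H]21 | intermediate
17 | bis(enol triflate) keto diester | COC(=O)C2=C(OS(=O)(=O)C(F)(F)F)CC[C@@H]1[C@H]3C(C(=O)OC)=C(OS(=O)(=O)C(F)(F)F)[C@H](CC3=O)[C@H]21 | intermediate
18 | (6'R)-alcohol bis(enol triflate) diester | COC(=O)C2=C(OS(=O)(=O)C(F)(F)F)CC[C@@H]1[C@H]3C(C(=O)OC)=C(OS(=O)(=O)C(F)(F)F)[C@H](C[C@H]3O)[C@H]21 | intermediate
19 | (6'S)-4-nitrobenzoate bis(enol triflate) diester | COC(=O)C2=C(OS(=O)(=O)C(F)(F)F)CC[C@@H]1[C@H]3C(C(=O)OC)=C(OS(=O)(=O)C(F)(F)F)[C@H](C[C@@H]3OC(=O)c4ccc(cc4)[N+](=O)[O-])[C@H]21 | intermediate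
20 | pent-1-yne | CCCC#C | starting material
21 | bis(pent-1-ynyl) diester 4-nitrobenzoate | COC(=O)C2=C(C#CCCC)CC[C@@H]1[C@H]3C(C(=O)OC)=C(C#CCCC)[C@H](C[C@@H]3OC(=O)c4ccc(cc4)[N+](=O)[O-])[C@H]21 | intermediate
22 | hydroxy bis(enynoic acid) | OC(=O)C2=C(C#CCCC)CC[C@@H]1[C@H]3C(C(=O)O)=C(C#CCCC)[C@H](C[C@@H]3O)[C@H]21 | intermediate
23 | target, (3Z,3'Z,6S,7R,4'R,6'S,7'S) | CCC/C=C1\OC(=O)C2=C1CC[C@@H]1[C@H]3C4=C(/C(=C/CCC)OC4=O)[C@H](C[C@@H]3O)[C@H]21 | target

**Totals**
Total step count: 15. Longest linear sequence: 13 steps (steps 2, 3, 4 and 6 to 15); steps 1 and 5 make the two side fragments.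

**Steps most likely to fail**

Step 6 (ring-A annulation). The β-keto ester methylene of 10 may condense with the aldehyde of 8 before the enamine has added to the vinyl ketone. Ring A would then close by a vinylogous path without catalyst control at C6 (poor facial selectivity), and the amine may also deconjugate the product. The fallback sets out from 8 and comes back at 12, and it installs the ring-A ester by carbonylation instead of by Knoevenagel condensation. The same aminocatalyst with but-3-en-2-one should give keto aldehyde F1. Acid-mediated aldol condensation (p-TsOH, toluene, 50 °C) should give the 4-substituted cyclohex-2-enone F2. α-Iodination (I2, pyridine, CH2Cl2) should give the 2-iodo enone F3. Palladium-catalysed methoxycarbonylation (Pd(OAc)2, PPh3, CO 1 atm, MeOH, iPr2NEt, DMF, 50 °C) should return to 12.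

Step 8 (key cascade). Proton transfer to the first-formed C4' enolate from the acidic C7a'–H, or base-induced γ-deprotonation (deconjugation) of the ring-A acceptor, may outrun the second conjugate addition. The cascade would then stop after ring B, or C6 would be lost. The fallback sets out from 14 and comes back at 15, and it closes the second ring through the neutral enol instead of the enolate. A buffered tertiary amine (Et3N/AcOH, CH2Cl2, −20 °C) is used so that only the 6-endo nitro-Michael addition takes place, and the monocyclic nitro ketone F4 is isolated. Brønsted acid catalysis (p-TsOH·H2O, toluene, 50 °C; acid-catalysed 6-exo Michael addition of the C4' enol) should then return to 15.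

Step 12 (inversion at C6'). Activation of the hindered C6' hydroxyl, which lies syn to ring A, may be slow, and elimination towards C5' may compete with substitution. The fallback sets out from 18 and comes back at 19, and it replaces substitution by thermodynamic equilibration of the carbinol. Ruthenium-catalysed hydrogen transfer (hydroxycyclopentadienyl ruthenium hydride dimer catalyst, toluene, 70 °C, a few mol% of ketone 17 as hydrogen shuttle) should favour the epimer with the hydroxyl anti to ring A, the (6'S)-alcohol F5. Acylation (4-nitrobenzoyl chloride, pyridine, DMAP, CH2Cl2) should return to 19.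

**Further compounds**
F1 | step 6 | keto aldehyde from 8 and but-3-en-2-one (methyl 2-[3-formyl-1-nitro-6-oxoheptan-2-yl]-3-oxo-5-(phenylsulfanyl)pentanoate, C6 and C7' as in 12) | O=C[C@H](CCC(C)=O)[C@H](C[N+](=O)[O-])C(C(=O)OC)C(=O)CCSc1ccccc1
F2 | step 6 | 4-substituted cyclohex-2-enone (12 without the ring ester) | O=C1C=C[C@H](CC1)[C@H](C[N+](=O)[O-])C(C(=O)OC)C(=O)CCSc1ccccc1
F3 | step 6 | 2-iodo enone (iodine at C7a) | O=C1C(I)=C[C@H](CC1)[C@H](C[N+](=O)[O-])C(C(=O)OC)C(=O)CCSc1ccccc1
F4 | step 8 | monocyclic nitro ketone (ring B closed at C5'–C6', C4'–C7 still open) | COC(=O)C1=C[C@H](CCC1=O)[C@H]1C(C(=O)OC)C(=O)CCC1[N+](=O)[O-]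
F5 | step 12 | (6'S)-alcohol bis(enol triflate) diester | COC(=O)C2=C(OS(=O)(=O)C(F)(F)F)CC[C@@H]1[C@H]3C(C(=O)OC)=C(OS(=O)(=O)C(F)(F)F)[C@H](C[C@@H]3O)[C@H]21
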